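Ring A is cut [3+3] at C1–C6 and C3–C4 (cadinane numbering). The precursor is an acyclic methyl ketone (C5 carbonyl flanked by C6 and C4) carrying a 4-oxo-2-enal (C10 ketone, C1=C2, C3 aldehyde) released from a furan. In one amine-buffered operation C6 adds to C1 (Michael, closing ring B) and C4 condenses with C3 (aldol, closing ring A). The step exploits that both ring-fusion carbons, C1 and C6, then sit α to carbonyls, so the trans-decalin forms under thermodynamic control, steered by the preset C7 and C8 centres. The C5 carbonyl is later erased with alkene transposition and C10 is methylenated.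

Key step: step 8

Remark: cadinane numbering is used for the skeleton (ring A = C1–C6 with C15 on C4; ring B = C1, C6–C10 with C14 on C10; C11–C13 on C7; ester oxygen on C8).

Step 1
Reactants: 1 furan; 2 (S)-epichlorohydrin
Product: 4 (S)-1-chloro-3-(furan-2-yl)propan-2-ol, via 2-furyllithium 3 (not isolated)
Conditions: n-BuLi, THF, 0 °C; then 2, BF3·OEt2, −78 °C; aq NH4Cl
Reagents that add atoms: none
Why: The BF3-activated epoxide should be opened by the aryllithium at its unsubstituted terminus (SN2) faster than chloride is displaced, so the chiral-pool carbinol centre becomes C8 unchanged.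

Step 2
Reactants: 4 (S)-1-chloro-3-(furan-2-yl)propan-2-ol
Product: 6 (S)-1-(furan-2-yl)but-3-en-2-ol, via epoxide 5 (not isolated)
Conditions: Me3S+ I−, n-BuLi, THF, −10 °C to 23 °C
Reagents that add atoms: trimethylsulfonium iodide, C[S+](C)C.[I-]
Why: Dimethylsulfonium methylide should close the chlorohydrin to the terminal epoxide, open it at CH2 and then lose Me2S from the β-alkoxy sulfonium ylide (one-carbon homologation of an epoxide to an allylic alcohol), leaving the C8 centre untouched.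

Step 3
Reactants: 6 (S)-1-(furan-2-yl)but-3-en-2-ol
Product: 7 (S)-2-{2-[(4-methoxybenzyl)oxy]but-3-en-1-yl}furan
Conditions: NaH, 4-methoxybenzyl chloride, Bu4NI (cat.), THF/DMF, 0 °C to 23 °C
Reagents that add atoms: 4-methoxybenzyl chloride, COc1ccc(CCl)cc1
Why: Williamson ether synthesis on the secondary allylic alkoxide gives an ether that is stable to organometallics and bases and removable oxidatively later.

Step 4
Reactants: 7 (S)-2-{2-[(4-methoxybenzyl)oxy]but-3-en-1-yl}furan; 8 but-3-en-2-one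
Product: 9 (3E,5S)-6-(furan-2-yl)-5-[(4-methoxybenzyl)oxy]hex-3-en-2-one
Conditions: second-generation Hoveyda–Grubbs catalyst RuCl2(H2IMes)(=CH-C6H4-2-O-i-Pr) (5 mol %), excess 8, CH2Cl2, 40 °C
Reagents that add atoms: none
Why: Olefin cross-metathesis between the slowly homodimerising branched allylic ether and the electron-poor enone should give the E-enone selectively.

Step 5
Reactants: 10 3,3-diethoxyprop-1-ene
Product: 12 2-bromo-3,3-diethoxyprop-1-ene, via dibromide 11 (not isolated)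
Conditions: Br2, CH2Cl2, −20 °C; then KOt-Bu (1.0 equiv), THF, −20 °C
Reagents that add atoms: bromine, BrBr
Why: Bromine addition followed by E2 loss of HBr (acidified C2–H, primary bromide leaving) gives the 2-bromoalkene, and one equivalent of base at low temperature avoids the second elimination to the alkyne.

Step 6
Reactants: 9 (3E,5S)-6-(furan-2-yl)-5-[(4-methoxybenzyl)oxy]hex-3-en-2-one; 12 2-bromo-3,3-diethoxyprop-1-ene
Product: 15 (4S,5S)-4-(3,3-diethoxyprop-1-en-2-yl)-6-(furan-2-yl)-5-[(4-methoxybenzyl)oxy]hexan-2-one, via vinyllithium 13 (not isolated), via divinylcuprate 14 (not isolated)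
Conditions: 12, t-BuLi (2 equiv), Et2O, −78 °C; CuI (0.5 equiv), −40 °C; then 9, −78 °C to −40 °C; aq NH4Cl
Reagents that add atoms: none
Why: Cuprate 1,4-addition to the γ-alkoxy E-enone should occur anti to the ether (Felkin–Anh-type transition state, C–O bond anti to the incoming cuprate, γ-H eclipsing the alkene), which sets C7; this anti relationship in the chain is the cis C7/C8 relationship of ring B.

Step 7
Reactants: 15 (4S,5S)-4-(3,3-diethoxyprop-1-en-2-yl)-6-(furan-2-yl)-5-[(4-methoxybenzyl)oxy]hexan-2-one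
Product: 16 (2Z,6S,7S)-7-(3,3-diethoxyprop-1-en-2-yl)-6-[(4-methoxybenzyl)oxy]-4,9-dioxodec-2-enal
Conditions: NBS, NaHCO3, acetone/H2O, −20 °C; used crude
Reagents that add atoms: water, O
Why: Bromination of the furan at C5, addition of water and ring opening should give the (Z)-4-oxo-2-enal (oxidative furan ring opening), the furan reacting far faster than the 1,1-disubstituted alkene or the anisyl ring.

Step 8
Reactants: 16 (2Z,6S,7S)-7-(3,3-diethoxyprop-1-en-2-yl)-6-[(4-methoxybenzyl)oxy]-4,9-dioxodec-2-enal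
Product: 19 (4aS,7S,8S,8aR)-8-(3,3-diethoxyprop-1-en-2-yl)-7-[(4-methoxybenzyl)oxy]-4,4a,6,7,8,8a-hexahydronaphthalene-1,5-dione, via Michael adduct 17 (not isolated), via aldol 18 (not isolated)
Conditions: pyrrolidine (0.5 equiv), AcOH (0.5 equiv), toluene, 23 °C then 50 °C
Reagents that add atoms: none
Why: Pyrrolidine/AcOH reversibly converts the methyl ketone into its enamines and the enal into an iminium ion; the C6 enamine adds to C1 (Michael), then C4 attacks the C3 aldehyde and the aldol dehydrates irreversibly to the C3=C4–C5=O enone. The closest known reaction type is the Robinson-type [3+3] annulation of a ketone with an enal (Michael addition then aldol condensation), run here doubly intramolecularly. Ring B closes 6-exo-trig in the Michael step and ring A closes 6-(enolexo)-exo-trig in the aldol step. C6 (α to the C5 carbonyl) and C1 (α to the C10 carbonyl) are both epimerisable under the buffer, so they are set thermodynamically: the trans fusion with the C7 side chain equatorial should prevail, because the other trans isomer puts that chain axial, whereas the axial C8 ether costs little next to the trigonal C10. The step needs Michael attack at C1 and not C2, secured by ring size (six against seven), and aldol closure by C4 onto the aldehyde, secured because the competing bridged aldols are reversible and cannot dehydrate at a bridgehead. It also needs the C8 ether to survive β to the C10 ketone, for which the weakly acidic buffer is chosen.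

Step 9
Reactants: 19 (4aS,7S,8S,8aR)-8-(3,3-diethoxyprop-1-en-2-yl)-7-[(4-methoxybenzyl)oxy]-4,4a,6,7,8,8a-hexahydronaphthalene-1,5-dione
Product: 20 (4aS,7S,8S,8aR)-8-(3,3-diethoxyprop-1-en-2-yl)-2-(hydroxymethyl)-7-[(4-methoxybenzyl)oxy]-4,4a,6,7,8,8a-hexahydronaphthalene-1,5-dione
Conditions: aq HCHO (37 %), DMAP (0.3 equiv), THF/H2O, 23 °C
Reagents that add atoms: formaldehyde, C=O
Why: Morita–Baylis–Hillman reaction of the cyclohexenone (DMAP adds to C3, the enolate hydroxymethylates C4, DMAP is expelled) should install C15 only on the enone, the saturated C10 ketone being inert under these mild conditions.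

Step 10
Reactants: 20 (4aS,7S,8S,8aR)-8-(3,3-diethoxyprop-1-en-2-yl)-2-(hydroxymethyl)-7-[(4-methoxybenzyl)oxy]-4,4a,6,7,8,8a-hexahydronaphthalene-1,5-dione
Product: 21 (4aS,7S,8S,8aR)-2-{[(tert-butyldimethylsilyl)oxy]methyl}-8-(3,3-diethoxyprop-1-en-2-yl)-7-[(4-methoxybenzyl)oxy]-4,4a,6,7,8,8a-hexahydronaphthalene-1,5-dione
Conditions: TBSCl, imidazole, CH2Cl2, 0 °C
Reagents that add atoms: tert-butyldimethylsilyl chloride, CC(C)(C)[Si](C)(C)Cl
Why: Silylation of the primary allylic alcohol protects C15–OH through the later acylation and adds steric shielding to the C5 carbonyl.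

Step 11
Reactants: 21 (4aS,7S,8S,8aR)-2-{[(tert-butyldimethylsilyl)oxy]methyl}-8-(3,3-diethoxyprop-1-en-2-yl)-7-[(4-methoxybenzyl)oxy]-4,4a,6,7,8,8a-hexahydronaphthalene-1,5-dione
Product: 22 (4aS,7S,8S,8aS)-2-{[(tert-butyldimethylsilyl)oxy]methyl}-8-(3,3-diethoxyprop-1-en-2-yl)-7-[(4-methoxybenzyl)oxy]-5-methylidene-4a,5,6,7,8,8a-hexahydronaphthalen-1(4H)-one
Conditions: Ph3PCH3Br (1.1 equiv), KHMDS, THF, −78 °C to 0 °C
Reagents that add atoms: methyltriphenylphosphonium bromide, C[P+](c1ccccc1)(c1ccccc1)c1ccccc1.[Br-]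
Why: Wittig methylenation should take the saturated C10 ketone in preference to the conjugated, α-branched C5 ketone, and any enolisation at C1 returns the already preferred trans-fused configuration.

Step 12
Reactants: 22 (4aS,7S,8S,8aS)-2-{[(tert-butyldimethylsilyl)oxy]methyl}-8-(3,3-diethoxyprop-1-en-2-yl)-7-[(4-methoxybenzyl)oxy]-5-methylidene-4a,5,6,7,8,8a-hexahydronaphthalen-1(4H)-one
Product: 23 4-methylbenzenesulfonylhydrazone of 22
Conditions: TsNHNH2, EtOH, 50 °C (no added acid)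
Reagents that add atoms: 4-methylbenzenesulfonohydrazide, Cc1ccc(cc1)S(=O)(=O)NN
Why: Condensation at the only remaining carbonyl (C5) gives the α,β-unsaturated tosylhydrazone, and the neutral conditions spare the conjugated acetal.

Step 13
Reactants: 23 4-methylbenzenesulfonylhydrazone of 22
Product: 24 tert-butyl{[(4aS,7S,8S,8aS)-8-(3,3-diethoxyprop-1-en-2-yl)-7-[(4-methoxybenzyl)oxy]-5-methylidene-3,4,4a,5,6,7,8,8a-octahydronaphthalen-2-yl]methoxy}dimethylsilane
Conditions: catecholborane, CHCl3, 0 °C; then NaOAc·3H2O, 60 °C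
Reagents that add atoms: none
Why: Hydride adds to C5 of the C=N bond, sulfinate is lost and the allylic diazene expels N2 with transfer of hydrogen to C3 (reduction of an enone tosylhydrazone with alkene transposition), which should place the alkene at C4=C5 and make C3 a methylene without creating a stereocentre.

Step 14
Reactants: 24 tert-butyl{[(4aS,7S,8S,8aS)-8-(3,3-diethoxyprop-1-en-2-yl)-7-[(4-methoxybenzyl)oxy]-5-methylidene-3,4,4a,5,6,7,8,8a-octahydronaphthalen-2-yl]methoxy}dimethylsilane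
Product: 25 (1S,2S,4aS,8aS)-7-{[(tert-butyldimethylsilyl)oxy]methyl}-1-(3,3-diethoxyprop-1-en-2-yl)-4-methylidene-1,2,3,4,4a,5,6,8a-octahydronaphthalen-2-ol
Conditions: DDQ, CH2Cl2/pH 7 buffer, 0 °C
Reagents that add atoms: none
Why: Oxidative cleavage of the 4-methoxybenzyl ether frees the axial C8 alcohol, while the buffer protects the acetal and the silyl ether.

Step 15
Reactants: 26 1,1,1,3,3,3-hexafluoropropan-2-yl acrylate; 27 (tert-butyldimethylsilyloxy)acetaldehyde
Product: 28 1,1,1,3,3,3-hexafluoropropan-2-yl (3S)-4-[(tert-butyldimethylsilyl)oxy]-3-hydroxy-2-methylidenebutanoate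
Conditions: β-isocupreidine (10 mol %), DMF, −55 °C
Reagents that add atoms: none
Why: Asymmetric Morita–Baylis–Hillman reaction, in which the quinuclidine nitrogen adds to the acrylate and the phenolic OH organises the aldehyde, should deliver the (S)-carbinol (the same facial sense that gives R-adducts with alkyl aldehydes).

Step 16
Reactants: 28 1,1,1,3,3,3-hexafluoropropan-2-yl (3S)-4-[(tert-butyldimethylsilyl)oxy]-3-hydroxy-2-methylidenebutanoate
Product: 29 1,1,1,3,3,3-hexafluoropropan-2-yl (3S)-3,4-bis[(tert-butyldimethylsilyl)oxy]-2-methylidenebutanoate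
Conditions: TBSOTf, 2,6-lutidine, CH2Cl2, −78 °C
Reagents that add atoms: tert-butyldimethylsilyl trifluoromethanesulfonate, CC(C)(C)[Si](C)(C)OS(=O)(=O)C(F)(F)F
Why: Silylation of the secondary alcohol blocks it during the later esterification.

Step 17
Reactants: 29 1,1,1,3,3,3-hexafluoropropan-2-yl (3S)-3,4-bis[(tert-butyldimethylsilyl)oxy]-2-methylidenebutanoate
Product: 30 (3S)-3,4-bis[(tert-butyldimethylsilyl)oxy]-2-methylidenebutanoic acid
Conditions: LiOH, THF/H2O, 0 °C; then 1 M HCl to pH 3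
Reagents that add atoms: lithium hydroxide, [Li+].[OH-]
Why: The activated hexafluoroisopropyl ester should hydrolyse under conditions mild enough to keep both silyl ethers and the acrylate.

Step 18
Reactants: 25 (1S,2S,4aS,8aS)-7-{[(tert-butyldimethylsilyl)oxy]methyl}-1-(3,3-diethoxyprop-1-en-2-yl)-4-methylidene-1,2,3,4,4a,5,6,8a-octahydronaphthalen-2-ol; 30 (3S)-3,4-bis[(tert-butyldimethylsilyl)oxy]-2-methylidenebutanoic acid
Product: 32 (1S,2S,4aS,8aS)-7-{[(tert-butyldimethylsilyl)oxy]methyl}-1-(3,3-diethoxyprop-1-en-2-yl)-4-methylidene-1,2,3,4,4a,5,6,8a-octahydronaphthalen-2-yl (3S)-3,4-bis[(tert-butyldimethylsilyl)oxy]-2-methylidenebutanoate, via mixed anhydride 31 (not isolated)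
Conditions: 30, 2,4,6-trichlorobenzoyl chloride, Et3N, THF, 23 °C; then 25, DMAP, toluene, 23 °C
Reagents that add atoms: none
Why: Yamaguchi esterification should acylate the hindered axial C8 alcohol with retention, and no lactone can form because C12 is still an acetal.

Step 19
Reactants: 32 (1S,2S,4aS,8aS)-7-{[(tert-butyldimethylsilyl)oxy]methyl}-1-(3,3-diethoxyprop-1-en-2-yl)-4-methylidene-1,2,3,4,4a,5,6,8a-octahydronaphthalen-2-yl (3S)-3,4-bis[(tert-butyldimethylsilyl)oxy]-2-methylidenebutanoate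
Product: 33 (1S,2S,4aS,8aS)-7-(hydroxymethyl)-4-methylidene-1-(3-oxoprop-1-en-2-yl)-1,2,3,4,4a,5,6,8a-octahydronaphthalen-2-yl (3S)-3,4-dihydroxy-2-methylidenebutanoate
Conditions: aq HF (48 %), MeCN, 0 °C to 23 °C
Reagents that add atoms: water, O
Why: Aqueous HF should cleave the three silyl ethers and hydrolyse the conjugated diethyl acetal to the enal in one operation, without touching the esters or the alkenes.

Step 20
Reactants: 33 (1S,2S,4aS,8aS)-7-(hydroxymethyl)-4-methylidene-1-(3-oxoprop-1-en-2-yl)-1,2,3,4,4a,5,6,8a-octahydronaphthalen-2-yl (3S)-3,4-dihydroxy-2-methylidenebutanoate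
Product: 34 2-[(1S,2S,4aS,8aS)-2-{[(3S)-3,4-dihydroxy-2-methylidenebutanoyl]oxy}-7-(hydroxymethyl)-4-methylidene-1,2,3,4,4a,5,6,8a-octahydronaphthalen-1-yl]prop-2-enoic acid
Conditions: NaClO2, NaH2PO4, 2-methylbut-2-ene, t-BuOH/H2O, 0 °C
Reagents that add atoms: sodium chlorite, [Na+].[O-]Cl=O
Why: Pinnick oxidation converts only the enal into the acrylic acid, the scavenger removing HOCl so that the alkenes and free alcohols should survive.

Compound list
1 | furan | c1ccoc1 | starting material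
2 | (S)-epichlorohydrin | ClC[C@@H]1CO1 | starting material
3 | 2-furyllithium (not isolated) | [Li]c1ccco1 | intermediate
4 | (S)-1-chloro-3-(furan-2-yl)propan-2-ol | ClC[C@@H](O)Cc1ccco1 | intermediate
5 | epoxide (S)-2-(furan-2-ylmethyl)oxirane (not isolated) | C1O[C@H]1Cc1ccco1 | intermediate
6 | (S)-1-(furan-2-yl)but-3-en-2-ol | C=C[C@@H](O)Cc1ccco1 | intermediate
7 | (S)-2-{2-[(4-methoxybenzyl)oxy]but-3-en-1-yl}furan | C=C[C@@H](OCc1ccc(OC)cc1)Cc1ccco1 | intermediate
8 | but-3-en-2-one (methyl vinyl ketone) | C=CC(C)=O | starting material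
9 | (3E,5S)-6-(furan-2-yl)-5-[(4-methoxybenzyl)oxy]hex-3-en-2-one | CC(=O)/C=C/[C@@H](OCc1ccc(OC)cc1)Cc1ccco1 | intermediate
10 | 3,3-diethoxyprop-1-ene (acrolein diethyl acetal) | C=CC(OCC)OCC | starting material
11 | dibromide 2,3-dibromo-1,1-diethoxypropane (racemic, not isolated) | BrCC(Br)C(OCC)OCC | intermediate
12 | 2-bromo-3,3-diethoxyprop-1-ene | C=C(Br)C(OCC)OCC | intermediate
13 | vinyllithium (3,3-diethoxyprop-1-en-2-yl)lithium (not isolated) | [Li]C(=C)C(OCC)OCC | intermediate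
14 | divinylcuprate lithium bis(3,3-diethoxyprop-1-en-2-yl)cuprate (not isolated) | [Li+].C=C([Cu-]C(=C)C(OCC)OCC)C(OCC)OCC | intermediate
15 | (4S,5S)-4-(3,3-diethoxyprop-1-en-2-yl)-6-(furan-2-yl)-5-[(4-methoxybenzyl)oxy]hexan-2-one | C=C(C(OCC)OCC)[C@@H]([C@@H](OCc1ccc(OC)cc1)Cc1ccco1)CC(C)=O | intermediate
16 | (2Z,6S,7S)-7-(3,3-diethoxyprop-1-en-2-yl)-6-[(4-methoxybenzyl)oxy]-4,9-dioxodec-2-enal | C=C(C(OCC)OCC)[C@@H]([C@@H](OCc1ccc(OC)cc1)CC(=O)/C=C\C=O)CC(C)=O | intermediate
17 | Michael adduct 2-[2-acetyl-3-(3,3-diethoxyprop-1-en-2-yl)-4-[(4-methoxybenzyl)oxy]-6-oxocyclohexyl]acetaldehyde (ring configuration as in 19; not isolated) | C=C(C(OCC)OCC)[C@@H]1[C@@H](C(C)=O)[C@H](CC=O)C(=O)C[C@@H]1OCc1ccc(OC)cc1 | intermediate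
18 | aldol 8-(3,3-diethoxyprop-1-en-2-yl)-3-hydroxy-7-[(4-methoxybenzyl)oxy]octahydronaphthalene-1,5-dione (trans-fused, carbinol epimers; not isolated) | C=C(C(OCC)OCC)[C@@H]1[C@H]2C(=O)CC(O)C[C@@H]2C(=O)C[C@@H]1OCc1ccc(OC)cc1 | intermediate
19 | (4aS,7S,8S,8aR)-8-(3,3-diethoxyprop-1-en-2-yl)-7-[(4-methoxybenzyl)oxy]-4,4a,6,7,8,8a-hexahydronaphthalene-1,5-dione (trans-fused; side chain equatorial, ether axial) | C=C(C(OCC)OCC)[C@@H]1[C@H]2C(=O)C=CC[C@@H]2C(=O)C[C@@H]1OCc1ccc(OC)cc1 | intermediate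
20 | (4aS,7S,8S,8aR)-8-(3,3-diethoxyprop-1-en-2-yl)-2-(hydroxymethyl)-7-[(4-methoxybenzyl)oxy]-4,4a,6,7,8,8a-hexahydronaphthalene-1,5-dione | C=C(C(OCC)OCC)[C@@H]1[C@H]2C(=O)C(CO)=CC[C@@H]2C(=O)C[C@@H]1OCc1ccc(OC)cc1 | intermediate
21 | (4aS,7S,8S,8aR)-2-{[(tert-butyldimethylsilyl)oxy]methyl}-8-(3,3-diethoxyprop-1-en-2-yl)-7-[(4-methoxybenzyl)oxy]-4,4a,6,7,8,8a-hexahydronaphthalene-1,5-dione | C=C(C(OCC)OCC)[C@@H]1[C@H]2C(=O)C(CO[Si](C)(C)C(C)(C)C)=CC[C@@H]2C(=O)C[C@@H]1OCc1ccc(OC)cc1 | intermediate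
22 | (4aS,7S,8S,8aS)-2-{[(tert-butyldimethylsilyl)oxy]methyl}-8-(3,3-diethoxyprop-1-en-2-yl)-7-[(4-methoxybenzyl)oxy]-5-methylidene-4a,5,6,7,8,8a-hexahydronaphthalen-1(4H)-one | C=C(C(OCC)OCC)[C@@H]1[C@H]2C(=O)C(CO[Si](C)(C)C(C)(C)C)=CC[C@@H]2C(=C)C[C@@H]1OCc1ccc(OC)cc1 | intermediate
23 | 4-methylbenzenesulfonylhydrazone of 22 (C=N isomers) | C=C(C(OCC)OCC)[C@@H]1[C@H]2C(=NNS(=O)(=O)c3ccc(C)cc3)C(CO[Si](C)(C)C(C)(C)C)=CC[C@@H]2C(=C)C[C@@H]1OCc1ccc(OC)cc1 | intermediate
24 | tert-butyl{[(4aS,7S,8S,8aS)-8-(3,3-diethoxyprop-1-en-2-yl)-7-[(4-methoxybenzyl)oxy]-5-methylidene-3,4,4a,5,6,7,8,8a-octahydronaphthalen-2-yl]methoxy}dimethylsilane | C=C(C(OCC)OCC)[C@@H]1[C@H]2C=C(CO[Si](C)(C)C(C)(C)C)CC[C@@H]2C(=C)C[C@@H]1OCc1ccc(OC)cc1 | intermediate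
25 | (1S,2S,4aS,8aS)-7-{[(tert-butyldimethylsilyl)oxy]methyl}-1-(3,3-diethoxyprop-1-en-2-yl)-4-methylidene-1,2,3,4,4a,5,6,8a-octahydronaphthalen-2-ol | C=C(C(OCC)OCC)[C@@H]1[C@H]2C=C(CO[Si](C)(C)C(C)(C)C)CC[C@@H]2C(=C)C[C@@H]1O | intermediate
26 | 1,1,1,3,3,3-hexafluoropropan-2-yl acrylate | C=CC(=O)OC(C(F)(F)F)C(F)(F)F | starting material
27 | (tert-butyldimethylsilyloxy)acetaldehyde | O=CCO[Si](C)(C)C(C)(C)C | starting material
28 | 1,1,1,3,3,3-hexafluoropropan-2-yl (3S)-4-[(tert-butyldimethylsilyl)oxy]-3-hydroxy-2-methylidenebutanoate | C=C(C(=O)OC(C(F)(F)F)C(F)(F)F)[C@H](O)CO[Si](C)(C)C(C)(C)C | intermediate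
29 | 1,1,1,3,3,3-hexafluoropropan-2-yl (3S)-3,4-bis[(tert-butyldimethylsilyl)oxy]-2-methylidenebutanoate | C=C(C(=O)OC(C(F)(F)F)C(F)(F)F)[C@H](O[Si](C)(C)C(C)(C)C)CO[Si](C)(C)C(C)(C)C | intermediate
30 | (3S)-3,4-bis[(tert-butyldimethylsilyl)oxy]-2-methylidenebutanoic acid | C=C(C(=O)O)[C@H](O[Si](C)(C)C(C)(C)C)CO[Si](C)(C)C(C)(C)C | intermediate
31 | mixed anhydride of 30 and 2,4,6-trichlorobenzoic acid (not isolated) | C=C(C(=O)OC(=O)c1c(Cl)cc(Cl)cc1Cl)[C@H](O[Si](C)(C)C(C)(C)C)CO[Si](C)(C)C(C)(C)C | intermediate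
32 | (1S,2S,4aS,8aS)-7-{[(tert-butyldimethylsilyl)oxy]methyl}-1-(3,3-diethoxyprop-1-en-2-yl)-4-methylidene-1,2,3,4,4a,5,6,8a-octahydronaphthalen-2-yl (3S)-3,4-bis[(tert-butyldimethylsilyl)oxy]-2-methylidenebutanoate | C=C(C(OCC)OCC)[C@@H]1[C@H]2C=C(CO[Si](C)(C)C(C)(C)C)CC[C@@H]2C(=C)C[C@@H]1OC(=O)C(=C)[C@H](O[Si](C)(C)C(C)(C)C)CO[Si](C)(C)C(C)(C)C | intermediate
33 | (1S,2S,4aS,8aS)-7-(hydroxymethyl)-4-methylidene-1-(3-oxoprop-1-en-2-yl)-1,2,3,4,4a,5,6,8a-octahydronaphthalen-2-yl (3S)-3,4-dihydroxy-2-methylidenebutanoate | C=C(C=O)[C@@H]1[C@H]2C=C(CO)CC[C@@H]2C(=C)C[C@@H]1OC(=O)C(=C)[C@H](O)CO | intermediate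
34 | 2-[(1S,2S,4aS,8aS)-2-{[(3S)-3,4-dihydroxy-2-methylidenebutanoyl]oxy}-7-(hydroxymethyl)-4-methylidene-1,2,3,4,4a,5,6,8a-octahydronaphthalen-1-yl]prop-2-enoic acid | C=C(C(=O)O)[C@@H]1[C@H]2C=C(CO)CC[C@@H]2C(=C)C[C@@H]1OC(=O)C(=C)[C@H](O)CO | target

Total step count: 20. Longest linear sequence: 16 steps (steps 1–4, 6–14 and 18–20).

Steps most likely to fail

Step 8. Under the equilibrating buffer the C8 ether, β to the C10 ketone, may be lost by E1cB elimination, and equilibration may leave mixtures of ring-fusion epimers. The fallback forms the two bonds in separate operations of different mechanism. It sets out from 9: the cuprate addition of step 6 is run with Me3SiCl and worked up without water, trapping the C6 enolate as {[(4S,5S)-4-(3,3-diethoxyprop-1-en-2-yl)-6-(furan-2-yl)-5-[(4-methoxybenzyl)oxy]hex-2-en-2-yl]oxy}trimethylsilane F1. Photooxygenation (O2, rose bengal, light, −78 °C, then Me2S) opens the furan without base to (2Z,6S,7S)-7-(3,3-diethoxyprop-1-en-2-yl)-6-[(4-methoxybenzyl)oxy]-4-oxo-9-[(trimethylsilyl)oxy]deca-2,8-dienal F2. BF3·OEt2 in CH2Cl2 at −78 °C then triggers an intramolecular Mukaiyama–Michael addition under kinetic control (chair-like transition state, C7 chain equatorial) to give keto aldehyde 17, now isolated. Brief treatment with pyrrolidinium acetate at 23 °C closes ring A, and the route is rejoined at 19.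

Step 11. The ylide may also attack the conjugated C5 carbonyl, or act as a base and trigger β-elimination of the C8 ether. The fallback defers the methylenation until C10 is the only carbonyl. It sets out from 21: NaBH4 in EtOH/CH2Cl2 at −78 °C should reduce the saturated ketone faster than the hindered enone, giving the C10-hydroxy enone F3. Condensation with TsNHNH2 gives its tosylhydrazone F4, and catecholborane then NaOAc·3H2O gives the transposed diene alcohol F5. Dess–Martin periodinane gives the diene ketone F6, and Ph3PCH3Br/KHMDS now meets a single carbonyl; the route is rejoined at 24.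

Step 12. Condensation at the hindered, conjugated C5 ketone may be slow, and the hydrazide may add to C3 instead (aza-Michael addition followed by pyrazoline formation). The fallback reaches the same transposed alkene through an allylic diazene made by substitution and not by condensation. It sets out from 22: Luche reduction (NaBH4, CeCl3·7H2O, MeOH, −78 °C) gives the allylic C5 alcohol F7. Mitsunobu displacement with 2-nitrobenzenesulfonylhydrazide (PPh3, diethyl azodicarboxylate, THF, −30 °C to 23 °C) gives the monoalkyl diazene, which loses N2 with delivery of hydrogen to C3; the route is rejoined at 24.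

Further compounds
F1 | step 8 | {[(4S,5S)-4-(3,3-diethoxyprop-1-en-2-yl)-6-(furan-2-yl)-5-[(4-methoxybenzyl)oxy]hex-2-en-2-yl]oxy}trimethylsilane (E/Z mixture) | C=C(C(OCC)OCC)[C@@H]([C@@H](OCc1ccc(OC)cc1)Cc1ccco1)C=C(C)O[Si](C)(C)C
F2 | step 8 | (2Z,6S,7S)-7-(3,3-diethoxyprop-1-en-2-yl)-6-[(4-methoxybenzyl)oxy]-4-oxo-9-[(trimethylsilyl)oxy]deca-2,8-dienal | C=C(C(OCC)OCC)[C@@H]([C@@H](OCc1ccc(OC)cc1)CC(=O)/C=C\C=O)C=C(C)O[Si](C)(C)C
F3 | step 11 | C10-hydroxy enone: 2-{[(tert-butyldimethylsilyl)oxy]methyl}-8-(3,3-diethoxyprop-1-en-2-yl)-5-hydroxy-7-[(4-methoxybenzyl)oxy]-4a,5,6,7,8,8a-hexahydronaphthalen-1(4H)-one (ring configuration as in 21, either carbinol epimer) | C=C(C(OCC)OCC)[C@@H]1[C@H]2C(=O)C(CO[Si](C)(C)C(C)(C)C)=CC[C@@H]2C(O)C[C@@H]1OCc1ccc(OC)cc1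
F4 | step 11 | 4-methylbenzenesulfonylhydrazone of F3 | C=C(C(OCC)OCC)[C@@H]1[C@H]2C(=NNS(=O)(=O)c3ccc(C)cc3)C(CO[Si](C)(C)C(C)(C)C)=CC[C@@H]2C(O)C[C@@H]1OCc1ccc(OC)cc1
F5 | step 11 | diene alcohol: 6-{[(tert-butyldimethylsilyl)oxy]methyl}-4-(3,3-diethoxyprop-1-en-2-yl)-3-[(4-methoxybenzyl)oxy]-1,2,3,4,4a,7,8,8a-octahydronaphthalen-1-ol (ring configuration as in 24) | C=C(C(OCC)OCC)[C@@H]1[C@H]2C=C(CO[Si](C)(C)C(C)(C)C)CC[C@@H]2C(O)C[C@@H]1OCc1ccc(OC)cc1
F6 | step 11 | diene ketone: 6-{[(tert-butyldimethylsilyl)oxy]methyl}-4-(3,3-diethoxyprop-1-en-2-yl)-3-[(4-methoxybenzyl)oxy]-3,4,4a,7,8,8a-hexahydronaphthalen-1(2H)-one (ring configuration as in 24) | C=C(C(OCC)OCC)[C@@H]1[C@H]2C=C(CO[Si](C)(C)C(C)(C)C)CC[C@@H]2C(=O)C[C@@H]1OCc1ccc(OC)cc1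
F7 | step 12 | allylic C5 alcohol: 2-{[(tert-butyldimethylsilyl)oxy]methyl}-8-(3,3-diethoxyprop-1-en-2-yl)-7-[(4-methoxybenzyl)oxy]-5-methylidene-1,4,4a,5,6,7,8,8a-octahydronaphthalen-1-ol (ring configuration as in 22, either carbinol epimer) | C=C(C(OCC)OCC)[C@@H]1[C@H]2C(O)C(CO[Si](C)(C)C(C)(C)C)=CC[C@@H]2C(=C)C[C@@H]1OCc1ccc(OC)cc1
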